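**Plan**

1. Numbering follows the guaiane skeleton: cyclopentane C1–C5 (C1 and C5 are the ring-fusion atoms, C4 carries the methylene C15); cycloheptane C1, C5–C10 (C6 ketone, C7 isopropyl, C9 ester, C10 methyl and hydroxyl).
2. Retrosynthesis: the C7–H/C10–OH pair is traced back to a C7–O–C10 ether bridge (reductive α-C–O cleavage). The homoallylic alcohol C1(OH)–C5(H)–C4=C15 is traced to the 1,5-epoxide of a 1(5),4(15)-dienone (formate hydrogenolysis), and C4–C5 to a Heck closure. Then C7–C8 and C9–C10 are cut together.
3. Enabling feature: the C10 hydroxyl oxygen lies 1,4 to C7, the α-carbon of the C6 ketone, across the seven-membered ring. Tied as an ether, ring C1/C5–C10 plus that oxygen is an 8-oxabicyclo[3.2.1]oct-3-en-2-one, the adduct of a pyrylium-type five-atom unit C7–C6–C5–C1–C10 (closed by O) with a vinyl ether C8=C9.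
4. Forward: trisubstituted furan → Achmatowicz pyranone → [5+2] cycloaddition closing the cycloheptenone and the temporary oxolane ring in one operation → cyclopentene ring by intramolecular Heck reaction → epoxide → hydrogenolysis → opening of the bridge.
5. Stereochemistry: absolute configuration, C9 and C10 from the catalytic endo-selective cycloaddition; C1 from epoxidation on the face of the bridge oxygen; C5 from anti hydride delivery through allylpalladium; C7 from protonation after the bridge oxygen leaves.

Key step: step 6

Remark: the enantiomer of the chiral catalyst in step 6 is chosen so that the (1S,5R,6R)-adduct 12 is formed.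

**Step 1**
Reactants: 1 3-bromo-2-methylfuran; 2 but-3-en-1-ylzinc bromide
Product: 3 3-(but-3-en-1-yl)-2-methylfuran
Conditions: Pd(dppf)Cl2 (3 mol %), THF, 60 °C
Reagents that add atoms: none
Why: Negishi cross-coupling of a 3-bromofuran with a primary alkylzinc halide is well precedented, the bidentate ferrocenyl diphosphine keeps β-hydride elimination and alkene migration slow, and no stereocentre is formed.

**Step 2**
Reactants: 3 3-(but-3-en-1-yl)-2-methylfuran; 4 2-methylpropanal
Product: 6 1-[4-(but-3-en-1-yl)-5-methylfuran-2-yl]-2-methylpropan-1-ol as the racemate, via furyllithium 5 (not isolated)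
Conditions: n-BuLi, THF, −78 → 0 °C; then 4, −78 °C → rt; H2O
Reagents that add atoms: none
Why: The only free α-position of the furan is lithiated selectively and the furyllithium adds 1,2 to the aldehyde; the carbinol centre is deliberately racemic, since it becomes a planar pyrylium carbon in step 6.

**Step 3**
Reactants: 6 1-[4-(but-3-en-1-yl)-5-methylfuran-2-yl]-2-methylpropan-1-ol
Product: 7 5-(but-3-en-1-yl)-6-hydroxy-6-methyl-2-(propan-2-yl)-2H-pyran-3(6H)-one (mixture of diastereomers)
Conditions: NBS, NaHCO3, NaOAc, THF/H2O (4:1), 0 °C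
Reagents that add atoms: water, O
Why: Achmatowicz rearrangement: bromonium attack on the electron-rich furan (much faster than on the terminal alkene), addition of water, ring opening to the ene-dione and hemiketalisation give the pyranone, whose two stereocentres are irrelevant because both become sp2 in step 6.

**Step 4**
Reactants: 7 5-(but-3-en-1-yl)-6-hydroxy-6-methyl-2-(propan-2-yl)-2H-pyran-3(6H)-one
Product: 8 3-(but-3-en-1-yl)-2-methyl-5-oxo-6-(propan-2-yl)-5,6-dihydro-2H-pyran-2-yl 3,4,5-trifluorobenzoate (mixture of diastereomers)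
Conditions: 3,4,5-trifluorobenzoyl chloride, Et3N, DMAP (cat.), CH2Cl2, 0 °C → rt
Reagents that add atoms: 3,4,5-trifluorobenzoyl chloride, O=C(Cl)c1cc(F)c(F)c(F)c1
Why: DMAP-catalysed O-acylation traps the cyclic hemiketal tautomer and turns its hydroxyl into the carboxylate leaving group needed for pyrylium formation.

**Step 5**
Reactants: 9 (4-methoxyphenyl)methanol
Product: 10 1-[(ethenyloxy)methyl]-4-methoxybenzene (4-methoxybenzyl vinyl ether)
Conditions: vinyl acetate, [Ir(cod)Cl]2 (1 mol %), Na2CO3, toluene, 100 °C
Reagents that add atoms: vinyl acetate, CC(=O)OC=C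
Why: Iridium-catalysed transfer vinylation of a primary alcohol with vinyl acetate gives the vinyl ether directly, and the 4-methoxybenzyl group is chosen because it can later be removed oxidatively without touching an epoxide, a ketone or an alkene.

**Step 6**
Reactants: 8 3-(but-3-en-1-yl)-2-methyl-5-oxo-6-(propan-2-yl)-5,6-dihydro-2H-pyran-2-yl 3,4,5-trifluorobenzoate; 10 4-methoxybenzyl vinyl ether
Product: 12 (1S,5R,6R)-4-(but-3-en-1-yl)-6-[(4-methoxyphenyl)methoxy]-5-methyl-1-(propan-2-yl)-8-oxabicyclo[3.2.1]oct-3-en-2-one, via aminopyrylium ion 11 (not isolated)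
Conditions: 10 (5 equiv), 1-(trans-2-aminocyclohexyl)-3-[3,5-bis(trifluoromethyl)phenyl]thiourea (15 mol %, enantiomer chosen for the required face), 1,3-bis[3,5-bis(trifluoromethyl)phenyl]thiourea (15 mol %), AcOH (15 mol %), toluene, rt
Reagents that add atoms: none
Why: The primary amine of the catalyst condenses with the ketone of 8 and the thiourea cocatalyst pulls off the trifluorobenzoate, so that the planar aminopyrylium ion 11 is formed, a five-atom, four-π-electron unit whose termini are the isopropyl-bearing carbon (future C7) and the methyl-bearing carbon (future C10); the electron-rich alkene 10 adds across these termini in a suprafacial [5+2] cycloaddition, and hydrolysis of the resulting iminium ion returns the ketone and the catalyst. The closest known reaction type is the aminothiourea-catalysed enantioselective intermolecular [5+2] cycloaddition of 6-acyloxypyranones with vinyl ethers, the asymmetric form of the classical base-mediated oxidopyrylium–alkene cycloaddition. Two rings close at once, the cycloheptenone (C1, C5–C10) and the oxolane (O, C7–C10), both by the same concerted addition of the alkene to one face of the pyrylium ring, which is why the oxygen bridge lies on one face at C7 and C10. C7 and C10 are therefore fixed relative to each other by the bridge, C9 by the endo orientation under the pyrylium ring that the alkoxy group of a vinyl ether normally adopts, and the absolute sense by the chiral cyclohexanediamine backbone of the catalyst, which covers one face of 11. The step needs 6-alkoxy regiochemistry, that is the CH2 end of 10 on C7 and the oxygenated end on C10, and this is secured by the polarisation of the vinyl ether and the larger orbital coefficient of the five-atom unit at the terminus next to the nitrogen-bearing carbon, as in simple oxidopyryliums. It also needs 10 to win over the pendant butenyl group and over dimerisation of 11, which the short tether (it cannot span both termini) and the fivefold excess of 10 secure.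

**Step 7**
Reactants: 12 (1S,5R,6R)-4-(but-3-en-1-yl)-6-[(4-methoxyphenyl)methoxy]-5-methyl-1-(propan-2-yl)-8-oxabicyclo[3.2.1]oct-3-en-2-one
Product: 13 (1S,5R,6R)-4-(but-3-en-1-yl)-3-iodo-6-[(4-methoxyphenyl)methoxy]-5-methyl-1-(propan-2-yl)-8-oxabicyclo[3.2.1]oct-3-en-2-one
Conditions: I2, pyridine, DMAP (cat.), CH2Cl2, rt, dark
Reagents that add atoms: iodine, II
Why: α-Iodination of an enone by the addition–elimination mechanism (conjugate addition of the pyridine base, iodination of the enolate, E1cB loss of the base) puts the halide on C5 for the ring closure and touches no stereocentre.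

**Step 8**
Reactants: 13 (1S,5R,6R)-4-(but-3-en-1-yl)-3-iodo-6-[(4-methoxyphenyl)methoxy]-5-methyl-1-(propan-2-yl)-8-oxabicyclo[3.2.1]oct-3-en-2-one
Product: 14 (7S,9R,10R)-7,10-epoxy-9-[(4-methoxyphenyl)methoxy]guaia-1(5),4(15)-dien-6-one
Conditions: Pd(OAc)2 (10 mol %), PPh3 (20 mol %), Ag2CO3, MeCN, 70 °C
Reagents that add atoms: none
Why: Intramolecular Heck reaction in the 5-exo-trig mode: oxidative addition at the vinyl iodide, insertion of the terminal alkene so that C5 bonds to its internal carbon C4, and β-hydride elimination of the only β-hydrogen (on C4) give the exocyclic methylene, while the silver salt scavenges iodide and keeps palladium hydride from moving the double bond.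

**Step 9**
Reactants: 14 (7S,9R,10R)-7,10-epoxy-9-[(4-methoxyphenyl)methoxy]guaia-1(5),4(15)-dien-6-one
Product: 15 (1S,5S,7S,9R,10S)-1,5:7,10-diepoxy-9-[(4-methoxyphenyl)methoxy]guai-4(15)-en-6-one
Conditions: t-BuOOH, benzyltrimethylammonium hydroxide (cat.), THF, 0 °C → rt
Reagents that add atoms: tert-butyl hydroperoxide, CC(C)(C)OO
Why: Weitz–Scheffer epoxidation: the tert-butyl peroxide anion adds to C1 of the enone and the enolate closes onto oxygen, attack coming from the face of the bridging oxygen because the other face is covered by the two-carbon bridge and its endo 4-methoxybenzyloxy group, which sets the C1–O bond (and the temporary C5–O bond) cis to the C10 oxygen, while the exocyclic alkene is inert to a nucleophilic oxidant.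

**Step 10**
Reactants: 15 (1S,5S,7S,9R,10S)-1,5:7,10-diepoxy-9-[(4-methoxyphenyl)methoxy]guai-4(15)-en-6-one
Product: 16 (1S,5S,7S,9R,10S)-1,5:7,10-diepoxy-9-hydroxyguai-4(15)-en-6-one
Conditions: DDQ, CH2Cl2/pH 7 buffer (10:1), 0 °C → rt
Reagents that add atoms: none
Why: Oxidative removal of the 4-methoxybenzyl ether by DDQ (hydride abstraction, hydrolysis of the oxocarbenium ion) under buffered neutral conditions leaves the alkenyl oxirane, the ketone and the ether bridge untouched.

**Step 11**
Reactants: 16 (1S,5S,7S,9R,10S)-1,5:7,10-diepoxy-9-hydroxyguai-4(15)-en-6-one; 17 (2Z)-2-methylbut-2-enoic acid (angelic acid)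
Product: 19 (1S,5S,7S,9R,10S)-1,5:7,10-diepoxy-6-oxoguai-4(15)-en-9-yl (2Z)-2-methylbut-2-enoate, via mixed anhydride 18 (not isolated)
Conditions: 17, 2,4,6-trichlorobenzoyl chloride, Et3N, toluene, rt; then 16, 75 °C
Reagents that add atoms: none
Why: Yamaguchi esterification through the mixed anhydride, run without DMAP so that the (Z)-double bond of the angelate does not isomerise to the tiglate, acylates the only hydroxyl group present, and it is placed here so that the final product never meets base.

**Step 12**
Reactants: 19 (1S,5S,7S,9R,10S)-1,5:7,10-diepoxy-6-oxoguai-4(15)-en-9-yl (2Z)-2-methylbut-2-enoate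
Product: 20 (1R,5S,7S,9R,10S)-7,10-epoxy-1-hydroxy-6-oxoguai-4(15)-en-9-yl (2Z)-2-methylbut-2-enoate
Conditions: Pd2(dba)3·CHCl3 (5 mol %), n-Bu3P (10 mol %), HCO2H, Et3N, 1,4-dioxane, rt
Reagents that add atoms: none
Why: Palladium-catalysed formate hydrogenolysis of an alkenyl oxirane: zerovalent palladium opens the C5–O bond with inversion to give an allylpalladium complex (C5–C4–C15) on the face opposite to the oxygen, the formate ligand loses carbon dioxide and the hydride passes from the metal to the former oxirane carbon C5, so that hydrogen enters anti to the C1 oxygen (trans ring fusion, C5 set), the double bond ends exocyclic as in the known formation of homoallylic alcohols, and the C1 hydroxyl is freed.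

**Step 13**
Reactants: 20 (1R,5S,7S,9R,10S)-7,10-epoxy-1-hydroxy-6-oxoguai-4(15)-en-9-yl (2Z)-2-methylbut-2-enoate
Product: 21 CNP0124926.1, (1R,5S,7R,9R,10S)-1,10-dihydroxy-6-oxoguai-4(15)-en-9-yl (2Z)-2-methylbut-2-enoate
Conditions: SmI2, THF/MeOH (10:1), −78 °C; then pH 7 buffer
Reagents that add atoms: none
Why: SmI2 reduction of an α-alkoxy ketone: the ketyl expels the C7–O bond, a second electron gives the trivalent samarium enolate and the C10 alkoxide, and methanol bound to that alkoxide is expected to protonate C7 on the face the oxygen has just left, which is also the isomer with the isopropyl group equatorial and cis to the C9 ester, while the ester and the exocyclic alkene are reduced far more slowly at −78 °C.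

**Compound list**

1 | 3-bromo-2-methylfuran | Cc1occc1Br | starting material
2 | but-3-en-1-ylzinc bromide | C=CCC[Zn]Br | starting material
3 | 3-(but-3-en-1-yl)-2-methylfuran | Cc1occc1CCC=C | intermediate
4 | 2-methylpropanal | CC(C)C=O | starting material
5 | [4-(but-3-en-1-yl)-5-methylfuran-2-yl]lithium | Cc1oc([Li])cc1CCC=C | intermediate
6 | 1-[4-(but-3-en-1-yl)-5-methylfuran-2-yl]-2-methylpropan-1-ol (racemate) | Cc1oc(C(O)C(C)C)cc1CCC=C | intermediate
7 | 5-(but-3-en-1-yl)-6-hydroxy-6-methyl-2-(propan-2-yl)-2H-pyran-3(6H)-one (mixture of diastereomers) | CC(C)C1OC(C)(O)C(CCC=C)=CC1=O | intermediate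
8 | 3-(but-3-en-1-yl)-2-methyl-5-oxo-6-(propan-2-yl)-5,6-dihydro-2H-pyran-2-yl 3,4,5-trifluorobenzoate (mixture of diastereomers) | CC(C)C1OC(C)(OC(=O)c2cc(F)c(F)c(F)c2)C(CCC=C)=CC1=O | intermediate
9 | (4-methoxyphenyl)methanol | COc1ccc(CO)cc1 | starting material
10 | 1-[(ethenyloxy)methyl]-4-methoxybenzene | C=COCc1ccc(OC)cc1 | intermediate
11 | 3-{[trans-2-({[3,5-bis(trifluoromethyl)phenyl]carbamothioyl}amino)cyclohexyl]amino}-5-(but-3-en-1-yl)-6-methyl-2-(propan-2-yl)pyrylium 3,4,5-trifluorobenzoate (hand of the aminothiourea not drawn) | CC(C)c1[o+]c(C)c(CCC=C)cc1NC2CCCCC2NC(=S)Nc3cc(C(F)(F)F)cc(C(F)(F)F)c3.[O-]C(=O)c4cc(F)c(F)c(F)c4 | intermediate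
12 | (1S,5R,6R)-4-(but-3-en-1-yl)-6-[(4-methoxyphenyl)methoxy]-5-methyl-1-(propan-2-yl)-8-oxabicyclo[3.2.1]oct-3-en-2-one (6-endo ether) | O=C1C=C(CCC=C)[C@@]2(C)O[C@]1(C(C)C)C[C@H]2OCc3ccc(OC)cc3 | intermediate
13 | (1S,5R,6R)-4-(but-3-en-1-yl)-3-iodo-6-[(4-methoxyphenyl)methoxy]-5-methyl-1-(propan-2-yl)-8-oxabicyclo[3.2.1]oct-3-en-2-one | O=C1C(I)=C(CCC=C)[C@@]2(C)O[C@]1(C(C)C)C[C@H]2OCc3ccc(OC)cc3 | intermediate
14 | (7S,9R,10R)-7,10-epoxy-9-[(4-methoxyphenyl)methoxy]guaia-1(5),4(15)-dien-6-one | O=C1C3=C(CCC3=C)[C@@]2(C)O[C@]1(C(C)C)C[C@H]2OCc4ccc(OC)cc4 | intermediate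
15 | (1S,5S,7S,9R,10S)-1,5:7,10-diepoxy-9-[(4-methoxyphenyl)methoxy]guai-4(15)-en-6-one (both oxygen bridges on one face) | O=C1[C@@]3(O4)[C@]4(CCC3=C)[C@@]2(C)O[C@]1(C(C)C)C[C@H]2OCc5ccc(OC)cc5 | intermediate
16 | (1S,5S,7S,9R,10S)-1,5:7,10-diepoxy-9-hydroxyguai-4(15)-en-6-one | O=C1[C@@]3(O4)[C@]4(CCC3=C)[C@@]2(C)O[C@]1(C(C)C)C[C@H]2O | intermediate
17 | (2Z)-2-methylbut-2-enoic acid (angelic acid) | C/C=C(/C)C(=O)O | starting material
18 | (2Z)-2-methylbut-2-enoic 2,4,6-trichlorobenzoic anhydride | C/C=C(/C)C(=O)OC(=O)c1c(Cl)cc(Cl)cc1Cl | intermediate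
19 | (1S,5S,7S,9R,10S)-1,5:7,10-diepoxy-6-oxoguai-4(15)-en-9-yl (2Z)-2-methylbut-2-enoate | O=C1[C@@]3(O4)[C@]4(CCC3=C)[C@@]2(C)O[C@]1(C(C)C)C[C@H]2OC(=O)/C(C)=C\C | intermediate
20 | (1R,5S,7S,9R,10S)-7,10-epoxy-1-hydroxy-6-oxoguai-4(15)-en-9-yl (2Z)-2-methylbut-2-enoate | O=C1[C@@H]3[C@](O)(CCC3=C)[C@@]2(C)O[C@]1(C(C)C)C[C@H]2OC(=O)/C(C)=C\C | intermediate
21 | CNP0124926.1, (1R,5S,7R,9R,10S)-1,10-dihydroxy-6-oxoguai-4(15)-en-9-yl (2Z)-2-methylbut-2-enoate | C=C1CC[C@@]2(O)[C@H]1C(=O)[C@@H](C(C)C)C[C@@H](OC(=O)/C(C)=C\C)[C@]2(C)O | target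

**Step count**

Total steps: 13. Longest linear sequence: 12 steps (steps 1–4 and 6–13; step 5 is a one-step side branch).

**Steps most likely to fail**

Step 6. The amine catalyst may condense only slowly with a ketone flanked by the isopropyl-bearing carbon, so that an uncatalysed racemic pathway or dimerisation of the five-atom unit takes over and enantiomeric purity drops. The two substituted termini and the neighbouring butenyl group may also erode regio- or endo-selectivity. The fallback sets out from 8 and 10. Without the chiral catalyst, N-methylpyrrolidine in MeCN at rt should ionise 8 to the free 5-(but-3-en-1-yl)-6-methyl-2-(propan-2-yl)pyrylium-3-olate F1. With 10 in excess this should give the cycloadduct as a racemate, that is 12 together with its mirror image, the (1R,5S,6S)-adduct F2. The two are separated by preparative supercritical-fluid chromatography on an amylose tris(3,5-dimethylphenylcarbamate) phase, and the route is rejoined at compound 12.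

Step 12. The allylpalladium intermediate carries the ketone on its substituted terminus and may slip to an oxygen-bound enolate that is protonated on either face before hydride arrives from the metal. Hydride may also go to the CH2 terminus and give the conjugated enone, and free phosphine may isomerise the (Z)-ester. The fallback sets out from 19. Luche reduction (NaBH4, CeCl3·7H2O, MeOH, −40 °C) should give the 6-alcohol of 19 F3; the hydroxyl is expected on the face of the two-carbon bridge, and either epimer serves. This plain alkenyl oxirane, with no carbonyl on the allyl terminus, is submitted to the same formate hydrogenolysis to give the 6-alcohol of 20 F4. Dess–Martin periodinane (NaHCO3, CH2Cl2, 0 °C) then oxidises the secondary C6 hydroxyl in the presence of the tertiary one, and the route is rejoined at compound 20.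

Step 13. Protonation of the samarium enolate may occur on the wrong face at C7. This cannot be repaired afterwards, because C5–H is the more acidic position and would epimerise or move the double bond into conjugation first. The unsaturated ester may also be partly reduced. The fallback sets out from 14 and opens the bridge before the C5 centre exists. SmI2 (THF/MeOH, −78 °C) on the dienone should give (7R,9R,10R)-10-hydroxy-9-[(4-methoxyphenyl)methoxy]guaia-1(5),4(15)-dien-6-one F5. There C7 can be equilibrated safely with a trace of DBU, since C5 is still sp2. Hydroxyl-directed nucleophilic epoxidation (t-BuOOH, benzyltrimethylammonium hydroxide) on the face of the C10 hydroxyl should give the 1,5-epoxide of F5 F6. DDQ then gives the 9,10-diol epoxide F7, and acylation of the secondary hydroxyl with 18 gives the 9-angelate F8. The formate hydrogenolysis of step 12 then becomes the last step and delivers compound 21 directly.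

**Further compounds**

F1 | step 6 | 5-(but-3-en-1-yl)-6-methyl-2-(propan-2-yl)pyrylium-3-olate | CC(C)c1[o+]c(C)c(CCC=C)cc1[O-]
F2 | step 6 | (1R,5S,6S)-4-(but-3-en-1-yl)-6-[(4-methoxyphenyl)methoxy]-5-methyl-1-(propan-2-yl)-8-oxabicyclo[3.2.1]oct-3-en-2-one (enantiomer of 12) | O=C1C=C(CCC=C)[C@]2(C)O[C@@]1(C(C)C)C[C@@H]2OCc3ccc(OC)cc3
F3 | step 12 | 6-alcohol of 19: 1,5:7,10-diepoxy-6-hydroxyguai-4(15)-en-9-yl (2Z)-2-methylbut-2-enoate, hydroxyl on the face of the two-carbon bridge, other centres as in 19 | O[C@@H]1[C@@]3(O4)[C@]4(CCC3=C)[C@@]2(C)O[C@]1(C(C)C)C[C@H]2OC(=O)/C(C)=C\C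
F4 | step 12 | 6-alcohol of 20: 7,10-epoxy-1,6-dihydroxyguai-4(15)-en-9-yl (2Z)-2-methylbut-2-enoate, other centres as in 20 | O[C@@H]1[C@@H]3[C@](O)(CCC3=C)[C@@]2(C)O[C@]1(C(C)C)C[C@H]2OC(=O)/C(C)=C\C
F5 | step 13 | (7R,9R,10R)-10-hydroxy-9-[(4-methoxyphenyl)methoxy]guaia-1(5),4(15)-dien-6-one | C=C1CCC2=C1C(=O)[C@@H](C(C)C)C[C@@H](OCc3ccc(OC)cc3)[C@]2(C)O
F6 | step 13 | 1,5-epoxide of F5, oxirane oxygen cis to the C10 hydroxyl | C=C1CC[C@@]2(O3)[C@]13C(=O)[C@@H](C(C)C)C[C@@H](OCc4ccc(OC)cc4)[C@]2(C)O
F7 | step 13 | 1,5-epoxy-9,10-dihydroxyguai-4(15)-en-6-one, configuration as in F6 | C=C1CC[C@@]2(O3)[C@]13C(=O)[C@@H](C(C)C)C[C@@H](O)[C@]2(C)O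
F8 | step 13 | 1,5-epoxy-10-hydroxy-6-oxoguai-4(15)-en-9-yl (2Z)-2-methylbut-2-enoate, configuration as in F6 | C=C1CC[C@@]2(O3)[C@]13C(=O)[C@@H](C(C)C)C[C@@H](OC(=O)/C(C)=C\C)[C@]2(C)O
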